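The syncarpic acid ring (5-hydroxy-2,2,6,6-tetramethylcyclohex-4-ene-1,3-dione) is disconnected into a dimethylmalonyl unit, C1(=O)–C2Me2–C3(=O), and the two carbons that flank the enol carbon C5: C4, which carries the benzylic stereocentre, and C6, a CMe2. Both are α to the same oxygenated carbon, so the ring is an isopropyl ketone doubly C-acylated by dimethylmalonyl dichloride. The key step does this in one flask on an acyclic triethylsilyl enol ether, closing the six-membered trione ring and creating its second quaternary carbon. The stereocentre is set earlier by an organocatalytic Friedel–Crafts addition of the acylphloroglucinol to an enal; benzyl ethers are removed last.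

Key step: step 8

Remark on the chemistry: the target is treated as the enol tautomer drawn. Lactol 8 is drawn as the ring isomer closed on the phenol next to the ring methyl group and is expected as a mixture of anomers; the isomer closed on the other ortho phenol would open to the same aldehyde in step 4.

Step 1
Reactants: 1 2-methylbenzene-1,3,5-triol; 2 3-phenylpropanoyl chloride
Product: 3 1-(2,4,6-trihydroxy-3-methylphenyl)-3-phenylpropan-1-one
Conditions: AlCl3 (3.5 equiv), PhNO2, rt to 60 °C; aq HCl work-up
Reagents that add atoms: none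
Why: Friedel–Crafts C-acylation of a phloroglucinol, in which the two open ring positions of 1 are equivalent and the first acyl group deactivates the ring toward a second acylation.

Step 2
Reactants: 4 3-phenylpropanal; 5 (triphenylphosphoranylidene)acetaldehyde
Product: 6 (E)-5-phenylpent-2-enal
Conditions: toluene, 80 °C
Reagents that add atoms: none
Why: Wittig olefination with a stabilised formyl ylide, which should give the E enal.

Step 3
Reactants: 3 1-(2,4,6-trihydroxy-3-methylphenyl)-3-phenylpropan-1-one; 6 (E)-5-phenylpent-2-enal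
Product: 8 1-[(4S)-2,5,7-trihydroxy-8-methyl-4-(2-phenylethyl)-3,4-dihydro-2H-chromen-6-yl]-3-phenylpropan-1-one (lactol as anomer mixture), via open-chain aldehyde 7 (not isolated)
Conditions: (R)-2-[diphenyl(trimethylsilyloxy)methyl]pyrrolidine (20 mol %), PhCO2H (20 mol %), CHCl3, 0 °C to rt
Reagents that add atoms: none
Why: Iminium-ion-catalysed asymmetric Friedel–Crafts conjugate addition of the phenol through its only free ring carbon, followed by hemiacetalisation, in which the CPh2(OSiMe3) group of the (R)-catalyst shields the Re face at C3 of the (E)-iminium ion so that the arene should add to the Si face and set the (S) centre.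

Step 4
Reactants: 8 lactol from step 3
Product: 9 (3S)-5-phenyl-3-[2,4,6-tris(benzyloxy)-3-methyl-5-(3-phenylpropanoyl)phenyl]pentanal
Conditions: BnBr (3.6 equiv), K2CO3 (4 equiv), DMF, rt to 40 °C
Reagents that add atoms: benzyl bromide, BrCc1ccccc1
Why: Williamson ether synthesis on the phenoxides, in which base opens the lactol to the phenoxide aldehyde so that all three phenols are benzylated and the aldehyde is released, the stereocentre being neither acidic nor next to a leaving group.

Step 5
Reactants: 9 tribenzyl aldehyde; 10 isopropenylmagnesium bromide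
Product: 11 (5S)-2-methyl-7-phenyl-5-[2,4,6-tris(benzyloxy)-3-methyl-5-(3-phenylpropanoyl)phenyl]hept-1-en-3-ol (both C3 epimers)
Conditions: THF, −78 °C; then water quench
Reagents that add atoms: none
Why: Grignard 1,2-addition, which should select the aldehyde over the aryl ketone flanked by two ortho benzyloxy groups; the new carbinol centre is not controlled and is removed in step 6.

Step 6
Reactants: 11 allylic alcohol
Product: 12 (5S)-2-methyl-7-phenyl-5-[2,4,6-tris(benzyloxy)-3-methyl-5-(3-phenylpropanoyl)phenyl]hept-1-en-3-one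
Conditions: Dess–Martin periodinane (1.3 equiv), CH2Cl2, 0 °C to rt
Reagents that add atoms: none
Why: Dess–Martin oxidation of a secondary allylic alcohol to the isopropenyl ketone under conditions that leave benzyl ethers and the remote stereocentre untouched.

Step 7
Reactants: 12 isopropenyl ketone
Product: 13 triethyl({(5S)-2-methyl-7-phenyl-5-[2,4,6-tris(benzyloxy)-3-methyl-5-(3-phenylpropanoyl)phenyl]hept-2-en-3-yl}oxy)silane
Conditions: Et3SiH (1.5 equiv), RhCl(PPh3)3 (2 mol %), toluene, 50 °C
Reagents that add atoms: triethylsilane, CC[SiH](CC)CC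
Why: Rhodium-catalysed 1,4-hydrosilylation of an enone, which should deliver the silyl enol ether with its double bond fixed on the CMe2 side and leave the hindered, non-conjugated aryl ketone as a ketone.

Step 8
Reactants: 13 triethylsilyl enol ether; 14 2,2-dimethylpropanedioyl dichloride (dimethylmalonyl dichloride)
Product: 16 5-hydroxy-2,2,6,6-tetramethyl-4-{(1R)-3-phenyl-1-[2,4,6-tris(benzyloxy)-3-methyl-5-(3-phenylpropanoyl)phenyl]propyl}cyclohex-4-ene-1,3-dione, via diketo acid chloride 15 (not isolated)
Conditions: 14 (1.3 equiv), ZnCl2 (1.2 equiv), CH2Cl2/Et2O, slow addition of 13, −20 °C to rt; then MgBr2·OEt2 (2.5 equiv), i-Pr2NEt (3 equiv), 0 °C to rt; aq citric acid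
Reagents that add atoms: none
Why: ZnCl2 activates one acyl chloride of 14 and the CMe2 terminus of silyl enol ether 13 is C-acylated with loss of Et3SiCl, forming the ketone-to-CMe2 bond and the new quaternary carbon of 15; MgBr2·OEt2/i-Pr2NEt then enolises the only enolisable position of the new 1,3-diketone (the CH2 next to the stereocentre), and the magnesium enolate attacks the remaining acyl chloride to close the ring, which tautomerises to the enol. The closest known reaction type is the Effenberger annulation (α,α′-double C-acylation of a ketone enol ether by a malonyl dichloride to a cyclohexane-1,3,5-trione), run here on an acyclic enol ether in two stages that are each known reactions (Lewis-acid acylation of silyl enol ethers by acyl chlorides; soft-enolisation C-acylation of ketones by acyl chlorides). The one ring closed, the six-membered carbocycle, forms by 6-(enolendo)-exo-trig attack of the enolate carbon on the acyl chloride. No stereocentre is created, and the existing benzylic centre is not enolisable and carries no leaving group, so it should pass through unchanged. The step needs regioselectivity (first acylation at CMe2, secured because the hydrosilylation placed the enol ether double bond there), C- over O-acylation in the closure (favoured by the magnesium chelate and the stability of the β-triketone enolate), and chemoselectivity over the aryl ketone (which is never turned into an enol ether and has no acyl chloride within reach of a six-membered closure).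

Step 9
Reactants: 16 tri-O-benzyl ether of the target
Product: 17 5-hydroxy-2,2,6,6-tetramethyl-4-{(1R)-3-phenyl-1-[2,4,6-trihydroxy-3-methyl-5-(3-phenylpropanoyl)phenyl]propyl}cyclohex-4-ene-1,3-dione (target)
Conditions: H2 (1 atm), 10% Pd/C, EtOAc, rt
Reagents that add atoms: none
Why: Hydrogenolysis of the three benzyl ethers on Pd/C under neutral conditions, which should spare the hydrogen-bonded aryl ketone and the tetrasubstituted enol double bond and avoid the acid or base that could ionise the benzylic centre or cyclise the ortho phenol onto the enol.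

Compound list
1 | 2-methylbenzene-1,3,5-triol | Cc1c(O)cc(O)cc1O | starting material
2 | 3-phenylpropanoyl chloride | O=C(Cl)CCc1ccccc1 | starting material
3 | 1-(2,4,6-trihydroxy-3-methylphenyl)-3-phenylpropan-1-one | Cc1c(O)cc(O)c(C(=O)CCc2ccccc2)c1O | intermediate
4 | 3-phenylpropanal | O=CCCc1ccccc1 | starting material
5 | (triphenylphosphoranylidene)acetaldehyde | O=CC=P(c1ccccc1)(c1ccccc1)c1ccccc1 | starting material
6 | (E)-5-phenylpent-2-enal | O=C/C=C/CCc1ccccc1 | intermediate
7 | (3S)-5-phenyl-3-[2,4,6-trihydroxy-3-methyl-5-(3-phenylpropanoyl)phenyl]pentanal (open-chain form, not isolated) | Cc1c(O)c(C(=O)CCc2ccccc2)c(O)c([C@@H](CCc2ccccc2)CC=O)c1O | intermediate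
8 | 1-[(4S)-2,5,7-trihydroxy-8-methyl-4-(2-phenylethyl)-3,4-dihydro-2H-chromen-6-yl]-3-phenylpropan-1-one (anomer mixture) | Cc1c(O)c(C(=O)CCc2ccccc2)c(O)c2[C@@H](CCc3ccccc3)CC(O)Oc12 | intermediate
9 | (3S)-5-phenyl-3-[2,4,6-tris(benzyloxy)-3-methyl-5-(3-phenylpropanoyl)phenyl]pentanal | Cc1c(OCc2ccccc2)c(C(=O)CCc2ccccc2)c(OCc2ccccc2)c([C@@H](CCc2ccccc2)CC=O)c1OCc1ccccc1 | intermediate
10 | isopropenylmagnesium bromide | C=C(C)[Mg]Br | starting material
11 | (5S)-2-methyl-7-phenyl-5-[2,4,6-tris(benzyloxy)-3-methyl-5-(3-phenylpropanoyl)phenyl]hept-1-en-3-ol (C3 epimers) | Cc1c(OCc2ccccc2)c(C(=O)CCc2ccccc2)c(OCc2ccccc2)c([C@@H](CCc2ccccc2)CC(O)C(C)=C)c1OCc1ccccc1 | intermediate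
12 | (5S)-2-methyl-7-phenyl-5-[2,4,6-tris(benzyloxy)-3-methyl-5-(3-phenylpropanoyl)phenyl]hept-1-en-3-one | Cc1c(OCc2ccccc2)c(C(=O)CCc2ccccc2)c(OCc2ccccc2)c([C@@H](CCc2ccccc2)CC(=O)C(C)=C)c1OCc1ccccc1 | intermediate
13 | triethyl({(5S)-2-methyl-7-phenyl-5-[2,4,6-tris(benzyloxy)-3-methyl-5-(3-phenylpropanoyl)phenyl]hept-2-en-3-yl}oxy)silane | Cc1c(OCc2ccccc2)c(C(=O)CCc2ccccc2)c(OCc2ccccc2)c([C@@H](CCc2ccccc2)CC(O[Si](CC)(CC)CC)=C(C)C)c1OCc1ccccc1 | intermediate
14 | 2,2-dimethylpropanedioyl dichloride | CC(C)(C(=O)Cl)C(=O)Cl | starting material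
15 | (7S)-2,2,4,4-tetramethyl-3,5-dioxo-9-phenyl-7-[2,4,6-tris(benzyloxy)-3-methyl-5-(3-phenylpropanoyl)phenyl]nonanoyl chloride (not isolated) | Cc1c(OCc2ccccc2)c(C(=O)CCc2ccccc2)c(OCc2ccccc2)c([C@@H](CCc2ccccc2)CC(=O)C(C)(C)C(=O)C(C)(C)C(=O)Cl)c1OCc1ccccc1 | intermediate
16 | 5-hydroxy-2,2,6,6-tetramethyl-4-{(1R)-3-phenyl-1-[2,4,6-tris(benzyloxy)-3-methyl-5-(3-phenylpropanoyl)phenyl]propyl}cyclohex-4-ene-1,3-dione | Cc1c(OCc2ccccc2)c(C(=O)CCc2ccccc2)c(OCc2ccccc2)c([C@@H](CCc2ccccc2)C2=C(O)C(C)(C)C(=O)C(C)(C)C2=O)c1OCc1ccccc1 | intermediate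
17 | 5-hydroxy-2,2,6,6-tetramethyl-4-{(1R)-3-phenyl-1-[2,4,6-trihydroxy-3-methyl-5-(3-phenylpropanoyl)phenyl]propyl}cyclohex-4-ene-1,3-dione | Cc1c(O)c(C(=O)CCc2ccccc2)c(O)c([C@@H](CCc2ccccc2)C2=C(O)C(C)(C)C(=O)C(C)(C)C2=O)c1O | target

Total step count: 9. Longest linear sequence: 8 steps (steps 1 and 3 to 9; step 2 is a one-step side branch).

Steps most likely to fail

1. Step 8. The hindered tetrasubstituted silyl enol ether may be O-acylated or may not react with the tertiary acyl chloride. In the closure, intermolecular acylation or O-cyclisation to an enol lactone may compete. Fallback, setting out from 13 and coming back at 16: a Mukaiyama aldol addition of 13 to methyl 2,2-dimethyl-3-oxopropanoate (BF3·OEt2, CH2Cl2, −78 °C) should give methyl (7S)-3-hydroxy-2,2,4,4-tetramethyl-5-oxo-9-phenyl-7-[2,4,6-tris(benzyloxy)-3-methyl-5-(3-phenylpropanoyl)phenyl]nonanoate F1, an aldehyde being a far better partner for a hindered enol ether and unable to O-acylate. Dess–Martin oxidation would give the diketo ester methyl (7S)-2,2,4,4-tetramethyl-3,5-dioxo-9-phenyl-7-[2,4,6-tris(benzyloxy)-3-methyl-5-(3-phenylpropanoyl)phenyl]nonanoate F2. A Dieckmann cyclisation of F2 (LiN(SiMe3)2, THF, −78 to 0 °C, then acid) should close the ring to 16 with loss of methanol.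

2. Step 3. The acyl-deactivated phenol may add too slowly to the hindered iminium ion, condensation at the aldehyde carbon may lead to a 2H-chromene, or facial selectivity may be poor. Fallback, setting out from 3 and 6 and coming back at 9: addition under an achiral, less hindered amine (pyrrolidine/PhCO2H, CHCl3) should give the racemic lactol 1-[2,5,7-trihydroxy-8-methyl-4-(2-phenylethyl)-3,4-dihydro-2H-chromen-6-yl]-3-phenylpropan-1-one F3. Benzylation as in step 4 would give racemic 5-phenyl-3-[2,4,6-tris(benzyloxy)-3-methyl-5-(3-phenylpropanoyl)phenyl]pentanal F4, whose enantiomers would be separated by preparative chromatography on a chiral stationary phase to supply 9.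

3. Step 4. The liberated aldehyde may undergo base-induced aldol self-condensation while the hydrogen-bonded phenol next to the acyl group is still being benzylated. Fallback, setting out from 8 and coming back at 11: excess isopropenylmagnesium bromide 10 (THF, −40 °C to rt) would add to the open form of the lactol while the magnesium phenoxides protect the aryl ketone as a vinylogous carboxylate, giving 1-{2,4,6-trihydroxy-3-[(3S)-5-hydroxy-6-methyl-1-phenylhept-6-en-3-yl]-5-methylphenyl}-3-phenylpropan-1-one F5. Selective benzylation of its three phenols (BnBr, K2CO3, acetone) would then give 11, no aldehyde ever being exposed to base.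

Further compounds
F1 | step 8 | methyl (7S)-3-hydroxy-2,2,4,4-tetramethyl-5-oxo-9-phenyl-7-[2,4,6-tris(benzyloxy)-3-methyl-5-(3-phenylpropanoyl)phenyl]nonanoate (C3 epimers) | Cc1c(OCc2ccccc2)c(C(=O)CCc2ccccc2)c(OCc2ccccc2)c([C@@H](CCc2ccccc2)CC(=O)C(C)(C)C(O)C(C)(C)C(=O)OC)c1OCc1ccccc1
F2 | step 8 | methyl (7S)-2,2,4,4-tetramethyl-3,5-dioxo-9-phenyl-7-[2,4,6-tris(benzyloxy)-3-methyl-5-(3-phenylpropanoyl)phenyl]nonanoate | Cc1c(OCc2ccccc2)c(C(=O)CCc2ccccc2)c(OCc2ccccc2)c([C@@H](CCc2ccccc2)CC(=O)C(C)(C)C(=O)C(C)(C)C(=O)OC)c1OCc1ccccc1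
F3 | step 3 | racemic 1-[2,5,7-trihydroxy-8-methyl-4-(2-phenylethyl)-3,4-dihydro-2H-chromen-6-yl]-3-phenylpropan-1-one | Cc1c(O)c(C(=O)CCc2ccccc2)c(O)c2C(CCc3ccccc3)CC(O)Oc12
F4 | step 3 | racemic 5-phenyl-3-[2,4,6-tris(benzyloxy)-3-methyl-5-(3-phenylpropanoyl)phenyl]pentanal | Cc1c(OCc2ccccc2)c(C(=O)CCc2ccccc2)c(OCc2ccccc2)c(C(CCc2ccccc2)CC=O)c1OCc1ccccc1
F5 | step 4 | 1-{2,4,6-trihydroxy-3-[(3S)-5-hydroxy-6-methyl-1-phenylhept-6-en-3-yl]-5-methylphenyl}-3-phenylpropan-1-one (carbinol epimers) | Cc1c(O)c(C(=O)CCc2ccccc2)c(O)c([C@@H](CCc2ccccc2)CC(O)C(C)=C)c1O
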